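**Retrosynthetic overview**

1. Feature: in the ten-membered ring C1–C10 the lactone carbinol C6 lies next to C7, which carries C11 with its two one-carbon arms C12 and C13. Read as C6(OH)–C7–C11(=C12), this is the homoallylic alcohol left by a [2,3]-Wittig shift of a C6–O–C12 ether.
2. Target ⇐ ester exchanges (O8 methacrylate, O2/O13 acetates) ⇐ 7(11)-butenolide (selenoxide elimination) ⇐ γ-lactone (hydroboration of C11=C12, oxidative lactonisation) ⇐ 4,5-epoxide (O6-directed) ⇐ (1(10)Z,4E)-cyclodecadien-6-ol.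
3. C15 ⇐ C4≡C5 alkyne (trans-hydroalumination, iodination, Stille); cyclodecenynol ⇐ transannular [2,3]-Wittig contraction of a thirteen-membered propargyl allyl ether, forming C6–C7.
4. Thirteen-membered ether ⇐ Williamson closure (C6–O–C12) ⇐ open chain from HWE (C7=C11), vinyllithium/epoxide (C9–C10), iodo-Wittig (C1=C10) and acetylide/epoxide (C3–C4); C2 and C8 both come from (R)-glycidol.
5. Ring order: 13-membered ether → 10-membered carbocycle → oxirane → butenolide.

Key step: step 17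

Remarks
- Locants C1–C15 are the germacrane locants of the target (C14 = methyl on C10, C15 = methyl on C4, C12 and C13 on C11). PMB = 4-methoxybenzyl, TBS = tert-butyldimethylsilyl, TIPS = triisopropylsilyl, THP = tetrahydropyran-2-yl, TOM-Cl = (triisopropylsiloxy)methyl chloride.
- Assumption: an α-oxy carbanion at C6 next to a γ,γ-disubstituted alkene would not form selectively beside the allylic C12–H, so C4–C5 is carried as an alkyne through the ring contraction (propargylic C6–H) and C15 is added afterwards; compound 29 is the (1(10)Z,4E)-cyclodecadien-6-ol.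
- C7 in 26–36 is drawn as the isomer expected from the anti pathway; it becomes sp2 in step 24, so either C7 epimer serves.
- The THP acetal carbon (4–21), the arylidene carbon of 13 and C11 of 32–35 are epimer mixtures and are left undefined in the SMILES.

**Route**

Step 1
Reactants: 1 (R)-glycidol
Product: 3 (S)-glycidyl 4-methoxybenzyl ether, via sodium glycidolate 2 (not isolated)
Conditions: NaH, PMBCl, Bu4NI (cat.), DMF, 0 °C → rt
Reagents that add atoms: 4-methoxybenzyl chloride COc1ccc(CCl)cc1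
Why: Williamson etherification of the primary alkoxide breaks no bond at the stereocentre (the Payne shift of glycidolate is degenerate), and the descriptor changes from R to S only through the priority rules.

Step 2
Reactants: 4 propargyl THP ether; 3 (S)-glycidyl PMB ether
Product: 6 (2S)-1-(PMB-oxy)-6-(THP-oxy)hex-4-yn-2-ol, via lithium acetylide 5 (not isolated)
Conditions: n-BuLi, THF, −78 °C; BF3·OEt2; then 3, −78 °C
Reagents that add atoms: none
Why: Yamaguchi–Hirao alkynylation, in which the BF3-activated epoxide is opened at its unsubstituted carbon (future C3), so the C–O stereocentre of 3 becomes C2 (S) unchanged.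

Step 3
Reactants: 6 homopropargylic alcohol
Product: 7 C2 TBS ether
Conditions: TBSCl, imidazole, DMF, rt
Reagents that add atoms: tert-butyldimethylsilyl chloride CC(C)(C)[Si](C)(C)Cl
Why: standard imidazole-promoted silylation of a secondary alcohol masks O2 until the end of the route.

Step 4
Reactants: 7 PMB ether
Product: 8 (2S)-2-(TBS-oxy)-6-(THP-oxy)hex-4-yn-1-ol
Conditions: DDQ, CH2Cl2/pH 7 buffer, 0 °C
Reagents that add atoms: none
Why: oxidative PMB cleavage (benzylic hydride abstraction by DDQ, hydrolysis of the oxocarbenium ion) should leave the silyl ether, the THP acetal and the alkyne untouched under buffered conditions.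

Step 5
Reactants: 8 primary alcohol
Product: 9 (2S)-2-(TBS-oxy)-6-(THP-oxy)hex-4-ynal
Conditions: Dess–Martin periodinane, NaHCO3, CH2Cl2, 0 °C → rt
Reagents that add atoms: none
Why: Dess–Martin oxidation under buffered, non-basic conditions should give the α-silyloxy aldehyde without epimerisation at C2.

Step 6
Reactants: 9 aldehyde
Product: 10 (2Z,4S)-4-(TBS-oxy)-2-iodo-8-(THP-oxy)oct-2-en-6-yne
Conditions: EtPPh3I, n-BuLi, THF, rt; I2, −78 °C; NaN(SiMe3)2, −78 → −20 °C; then 9, −78 °C
Reagents that add atoms: ethyltriphenylphosphonium iodide CC[P+](c1ccccc1)(c1ccccc1)c1ccccc1.[I-]; iodine II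
Why: Stork–Zhao-type Wittig olefination with the α-iodoethylidene ylide gives the trisubstituted vinyl iodide with iodine cis to the C2 chain (Z), the geometry that becomes the Z C1=C10 alkene.

Step 7
Reactants: 10 Z-vinyl iodide; 3 (S)-glycidyl PMB ether (second use)
Product: 12 (2S,4Z,6S)-6-(TBS-oxy)-1-(PMB-oxy)-4-methyl-10-(THP-oxy)dec-4-en-8-yn-2-ol, via vinyllithium 11 (not isolated)
Conditions: t-BuLi (2 equiv), Et2O, −78 °C; BF3·OEt2; then 3, −78 °C
Reagents that add atoms: none
Why: iodine–lithium exchange with retention of alkene geometry (Et2O at −78 °C keeps O→C silyl migration slow) and BF3-assisted opening of the epoxide at CH2 form C9–C10 and bring in C8 (S) from the chiral pool.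

Step 8
Reactants: 12 C8 alcohol with C7 PMB ether
Product: 13 C7,C8 4-methoxybenzylidene acetal
Conditions: DDQ, 4 Å MS, CH2Cl2 (anhydrous), 0 °C
Reagents that add atoms: none
Why: under anhydrous conditions the PMB oxocarbenium ion formed by DDQ is trapped by the neighbouring C8 hydroxyl to give the dioxolane (Oikawa–Yonemitsu oxidative acetalisation).

Step 9
Reactants: 13 arylidene acetal
Product: 14 (2S,4Z,6S)-6-(TBS-oxy)-2-(PMB-oxy)-4-methyl-10-(THP-oxy)dec-4-en-8-yn-1-ol
Conditions: i-Bu2AlH, CH2Cl2, −78 → 0 °C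
Reagents that add atoms: none
Why: regioselective reductive acetal opening, in which the aluminium binds the less hindered primary oxygen and cleaves its C–O bond, so PMB ends on the secondary O8 and C7–OH is set free.

Step 10
Reactants: 14 primary alcohol
Product: 15 (2S,4Z,6S)-6-(TBS-oxy)-2-(PMB-oxy)-4-methyl-10-(THP-oxy)dec-4-en-8-ynal
Conditions: Dess–Martin periodinane, NaHCO3, CH2Cl2, 0 °C → rt
Reagents that add atoms: none
Why: Dess–Martin oxidation gives the α-alkoxy aldehyde under conditions that should not epimerise C8.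

Step 11
Reactants: 16 triethyl phosphonoacetate
Product: 18 ethyl 2-(diethoxyphosphoryl)-3-(triisopropylsilyloxy)propanoate, via sodium phosphonoacetate enolate 17 (not isolated)
Conditions: NaH, THF, 0 °C; TOM-Cl, 0 °C → rt
Reagents that add atoms: (triisopropylsiloxy)methyl chloride ClCO[Si](C(C)C)(C(C)C)C(C)C
Why: C-alkylation of the stabilised phosphonate carbanion by a reactive α-chloro ether (SN2) installs the future C13 oxymethyl arm.

Step 12
Reactants: 15 aldehyde; 18 phosphonate
Product: 19 ethyl (2E,4S,6Z,8S)-8-(TBS-oxy)-4-(PMB-oxy)-6-methyl-12-(THP-oxy)-2-[(TIPS-oxy)methyl]dodeca-2,6-dien-10-ynoate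
Conditions: LiCl, DBU, MeCN, 0 °C → rt
Reagents that add atoms: none
Why: Horner–Wadsworth–Emmons olefination under Masamune–Roush conditions (weak amine base, lithium chelation) should avoid aldehyde epimerisation and β-elimination of the phosphonate and give the enoate with the ester (C12) trans to C8.

Step 13
Reactants: 19 enoate
Product: 20 C12 allylic alcohol
Conditions: i-Bu2AlH, CH2Cl2, −78 °C
Reagents that add atoms: none
Why: 1,2-reduction of the enoate by DIBAL-H at low temperature; no other group in 19 is reducible under these conditions.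

Step 14
Reactants: 20 allylic alcohol
Product: 21 C12 allylic chloride
Conditions: NCS, Me2S, CH2Cl2, −20 → 0 °C
Reagents that add atoms: N-chlorosuccinimide ClN1C(=O)CCC1=O
Why: Corey–Kim chlorination converts the primary allylic alcohol through its alkoxysulfonium salt into the chloride under neutral conditions without allylic transposition.

Step 15
Reactants: 21 THP ether
Product: 22 C6 propargylic alcohol bearing the C12 chloride
Conditions: PPTS (cat.), MeOH, rt
Reagents that add atoms: none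
Why: acid-catalysed transacetalisation to methanol removes the THP group, PPTS being too weak at rt to cleave the secondary TBS, primary TIPS or PMB ethers or to solvolyse the primary allylic chloride.

Step 16
Reactants: 22 hydroxy chloride
Product: 24 thirteen-membered propargyl allyl ether, via sodium alkoxide 23 (not isolated)
Conditions: NaH, Bu4NI (cat.), THF, slow addition, 0.002 M, 50 °C
Reagents that add atoms: none
Why: intramolecular Williamson etherification (SN2 of the propargylic alkoxide at the primary allylic carbon) under high dilution, helped by the alkyne and the two alkenes, which restrict the chain.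

Step 17
Reactants: 24 thirteen-membered propargyl allyl ether
Product: 26 (6S,7S)-cyclodec-1(10)-en-4-yn-6-ol with the 3-(TIPS-oxy)prop-1-en-2-yl group on C7, via C6-lithiated ether 25 (not isolated)
Conditions: n-BuLi, THF, −78 °C; H2O
Reagents that add atoms: none
Why: n-BuLi removes a C6 proton, the only α-oxy propargylic C–H of 24 and far more acidic than the allylic C12–H, the PMB benzylic C–H or C3–H, and the carbanion 25 bonds to C7 through a five-membered envelope (C6, O, C12, C11, C7) while the C12–O bond breaks and C11=C12 forms, a concerted [2,3]-Wittig shift. The closest known reaction type is the [2,3]-Wittig ring contraction of thirteen-membered propargyl allyl ethers to cyclodecenynols. The ten-membered carbocycle is closed by transannular C6–C7 bond formation inside the thirteen-membered ring, a contraction by three atoms in which the ether oxygen ends as the C6 alkoxide. C7 is set by the alkene face, since A(1,3) strain between C8 and the cis C13 methylene holds H8 in the alkene plane and C6 adds anti to the C8–OPMB bond; C6 is set relative to C7 by the envelope with the alkynyl group exo on the allyl unit whose C12 is trans to C8 (anti pathway), which places O6 trans to the C7 side chain and on the face of O8, the 6S configuration of the target, with C5 and C9 gauche as the tether requires. The step needs regioselective lithiation and the 6S outcome; the propargylic position secures the first and the C8 stereocentre the second, and only C6 matters because C7 later becomes sp2.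

Step 18
Reactants: 26 cyclodecenynol
Product: 28 (4Z)-4-iodo-cyclodeca-1(10),4-dien-6-ol, via cyclic vinylaluminate 27 (not isolated)
Conditions: NaAlH2(OCH2CH2OMe)2 (Red-Al), THF, 0 °C → rt; I2, −78 °C
Reagents that add atoms: iodine II
Why: hydroxyl-directed trans-hydroalumination of the propargylic alcohol (hydride to C5, aluminium to C4 in a five-membered alkoxyaluminate) and iodinolysis with retention give the vinyl iodide with iodine cis to C6, so C3 and C6 are trans in the ring (Corey's 3-iodoallylic alcohol method).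

Step 19
Reactants: 28 vinyl iodide
Product: 29 (1(10)Z,4E)-4,10-dimethylcyclodeca-1(10),4-dien-6-ol with O2-TBS, O8-PMB and the 3-(TIPS-oxy)prop-1-en-2-yl group on C7
Conditions: Me4Sn, Pd2(dba)3 (cat.), AsPh3, CuI (cat.), NMP, 60 °C
Reagents that add atoms: tetramethylstannane C[Sn](C)(C)C
Why: Stille coupling replaces iodine by methyl with retention of alkene geometry, giving the 4E alkene with C15 cis to C6, and tolerates the free allylic alcohol.

Step 20
Reactants: 29 dienol
Product: 30 (4R,5R,6S)-4,5-epoxy alcohol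
Conditions: Ti(OiPr)4, t-BuOOH, 4 Å MS, CH2Cl2, −20 °C
Reagents that add atoms: tert-butyl hydroperoxide CC(C)(C)OO
Why: hydroxyl-directed epoxidation reaches only the allylic C4=C5 bond; A(1,3) strain between C15 and C6 keeps H6 in the alkene plane so that O6 lies on the exposed outer face of the E-alkene and oxygen is delivered there, giving the threo (4R,5R) epoxy alcohol.

Step 21
Reactants: 30 epoxy alcohol
Product: 32 C6,C12-diol (C11 epimers), via bis-borane 31 (not isolated)
Conditions: 9-BBN (2.5 equiv), THF, 0 °C → rt; NaOH, H2O2, 0 °C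
Reagents that add atoms: hydrogen peroxide OO
Why: 9-BBN hydroborates the 1,1-disubstituted C11=C12 bond far faster than the trisubstituted C1=C10 bond and places boron on terminal C12 (anti-Markovnikov), and alkaline peroxide oxidation gives the primary alcohol; the C11 configuration is irrelevant.

Step 22
Reactants: 32 diol
Product: 34 trans-fused 6,12-lactone, via lactol 33 (not isolated)
Conditions: PhI(OAc)2, TEMPO (cat.), CH2Cl2, rt
Reagents that add atoms: none
Why: TEMPO/PhI(OAc)2 oxidises only the primary alcohol, the aldehyde is trapped by O6 as the lactol and this is oxidised on to the γ-lactone (oxidative lactonisation of a 1,4-diol).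

Step 23
Reactants: 34 lactone
Product: 36 (11R)-11-phenylselanyl lactone, via lithium enolate 35 (not isolated)
Conditions: LiN(iPr)2, THF, −78 °C; PhSeBr, −78 °C
Reagents that add atoms: phenylselenenyl bromide Br[Se]c1ccccc1
Why: kinetic lactone enolate formation and immediate selenenylation at −78 °C, with PhSeBr approaching the enolate face anti to C8 and therefore cis to H7, the arrangement the syn-elimination needs.

Step 24
Reactants: 36 selenide
Product: 38 7(11)-butenolide, via selenoxide 37 (not isolated)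
Conditions: 30% H2O2, pyridine, CH2Cl2, 0 °C → rt
Reagents that add atoms: none
Why: selenoxide syn-elimination takes the cis H7 (elimination towards the oxygen-bearing C13 is disfavoured), giving the tetrasubstituted C7=C11 bond and erasing the C7 and C11 stereocentres.

Step 25
Reactants: 38 PMB ether
Product: 39 C8 alcohol
Conditions: DDQ, CH2Cl2/pH 7 buffer, 0 °C
Reagents that add atoms: none
Why: oxidative PMB cleavage under buffered conditions should leave the silyl ethers, the epoxide and the butenolide untouched.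

Step 26
Reactants: 39 C8 alcohol
Product: 40 C8 methacrylate
Conditions: methacrylic anhydride, Et3N, DMAP (cat.), CH2Cl2, 0 °C → rt
Reagents that add atoms: methacrylic anhydride C=C(C)C(=O)OC(=O)C(C)=C
Why: DMAP-catalysed acyl transfer to the secondary alcohol, done while O2 and O13 are still silylated so that no acyl group can migrate between O13 and O8.

Step 27
Reactants: 40 bis-silyl ether
Product: 41 C2,C13-diol
Conditions: HF·pyridine, pyridine, THF, 0 °C → rt
Reagents that add atoms: none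
Why: buffered fluoride desilylation removes the secondary TBS and primary TIPS ethers without the base that could deprotonate the butenolide at C6 or the strong acid that could open the epoxide.

Step 28
Reactants: 41 diol
Product: 42 CNP0268364.3
Conditions: Ac2O, pyridine, DMAP (cat.), CH2Cl2, 0 °C
Reagents that add atoms: acetic anhydride CC(=O)OC(C)=O
Why: acetylation of the primary allylic and secondary allylic hydroxyls completes the target without touching a stereocentre.

**Compound list**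

1 | (R)-glycidol, (R)-oxiran-2-ylmethanol | OC[C@@H]1CO1 | starting material
2 | sodium (R)-oxiran-2-ylmethanolate | [Na+].[O-]C[C@@H]1CO1 | intermediate
3 | (S)-2-[(4-methoxybenzyloxy)methyl]oxirane | COc1ccc(COC[C@@H]2CO2)cc1 | intermediate
4 | 2-(prop-2-yn-1-yloxy)tetrahydro-2H-pyran | C#CCOC1CCCCO1 | starting material
5 | [3-(tetrahydropyran-2-yloxy)prop-1-yn-1-yl]lithium | [Li]C#CCOC1CCCCO1 | intermediate
6 | (2S)-1-(4-methoxybenzyloxy)-6-(tetrahydropyran-2-yloxy)hex-4-yn-2-ol | COc1ccc(COC[C@@H](O)CC#CCOC2CCCCO2)cc1 | intermediate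
7 | tert-butyl{[(2S)-1-(4-methoxybenzyloxy)-6-(tetrahydropyran-2-yloxy)hex-4-yn-2-yl]oxy}dimethylsilane | COc1ccc(COC[C@@H](O[Si](C)(C)C(C)(C)C)CC#CCOC2CCCCO2)cc1 | intermediate
8 | (2S)-2-(tert-butyldimethylsilyloxy)-6-(tetrahydropyran-2-yloxy)hex-4-yn-1-ol | OC[C@@H](O[Si](C)(C)C(C)(C)C)CC#CCOC1CCCCO1 | intermediate
9 | (2S)-2-(tert-butyldimethylsilyloxy)-6-(tetrahydropyran-2-yloxy)hex-4-ynal | O=C[C@@H](O[Si](C)(C)C(C)(C)C)CC#CCOC1CCCCO1 | intermediate
10 | (2Z,4S)-4-(tert-butyldimethylsilyloxy)-2-iodo-8-(tetrahydropyran-2-yloxy)oct-2-en-6-yne | C/C(I)=C/[C@@H](O[Si](C)(C)C(C)(C)C)CC#CCOC1CCCCO1 | intermediate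
11 | [(4S)-4-(tert-butyldimethylsilyloxy)-8-(tetrahydropyran-2-yloxy)oct-2-en-6-yn-2-yl]lithium, lithium cis to the C4 chain (geometry of 10 retained) | C/C([Li])=C/[C@@H](O[Si](C)(C)C(C)(C)C)CC#CCOC1CCCCO1 | intermediate
12 | (2S,4Z,6S)-6-(tert-butyldimethylsilyloxy)-1-(4-methoxybenzyloxy)-4-methyl-10-(tetrahydropyran-2-yloxy)dec-4-en-8-yn-2-ol | COc1ccc(COC[C@@H](O)C/C(C)=C\[C@@H](O[Si](C)(C)C(C)(C)C)CC#CCOC2CCCCO2)cc1 | intermediate
13 | (4S)-4-[(2Z,4S)-4-(tert-butyldimethylsilyloxy)-2-methyl-8-(tetrahydropyran-2-yloxy)oct-2-en-6-yn-1-yl]-2-(4-methoxyphenyl)-1,3-dioxolane | COc1ccc(C2OC[C@@H](O2)C/C(C)=C\[C@@H](O[Si](C)(C)C(C)(C)C)CC#CCOC3CCCCO3)cc1 | intermediate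
14 | (2S,4Z,6S)-6-(tert-butyldimethylsilyloxy)-2-(4-methoxybenzyloxy)-4-methyl-10-(tetrahydropyran-2-yloxy)dec-4-en-8-yn-1-ol | OC[C@@H](OCc1ccc(OC)cc1)C/C(C)=C\[C@@H](O[Si](C)(C)C(C)(C)C)CC#CCOC1CCCCO1 | intermediate
15 | (2S,4Z,6S)-6-(tert-butyldimethylsilyloxy)-2-(4-methoxybenzyloxy)-4-methyl-10-(tetrahydropyran-2-yloxy)dec-4-en-8-ynal | O=C[C@@H](OCc1ccc(OC)cc1)C/C(C)=C\[C@@H](O[Si](C)(C)C(C)(C)C)CC#CCOC1CCCCO1 | intermediate
16 | triethyl phosphonoacetate | CCOC(=O)CP(=O)(OCC)OCC | starting material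
17 | sodium salt (enolate) of triethyl phosphonoacetate | CCOC(=O)[CH-]P(=O)(OCC)OCC.[Na+] | intermediate
18 | ethyl 2-(diethoxyphosphoryl)-3-(triisopropylsilyloxy)propanoate (racemic) | CCOC(=O)C(CO[Si](C(C)C)(C(C)C)C(C)C)P(=O)(OCC)OCC | intermediate
19 | ethyl (2E,4S,6Z,8S)-8-(tert-butyldimethylsilyloxy)-4-(4-methoxybenzyloxy)-6-methyl-12-(tetrahydropyran-2-yloxy)-2-[(triisopropylsilyloxy)methyl]dodeca-2,6-dien-10-ynoate (ester trans to C8) | CCOC(=O)/C(CO[Si](C(C)C)(C(C)C)C(C)C)=C/[C@@H](OCc1ccc(OC)cc1)C/C(C)=C\[C@@H](O[Si](C)(C)C(C)(C)C)CC#CCOC1CCCCO1 | intermediate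
20 | (2Z,4S,6Z,8S)-8-(tert-butyldimethylsilyloxy)-4-(4-methoxybenzyloxy)-6-methyl-12-(tetrahydropyran-2-yloxy)-2-[(triisopropylsilyloxy)methyl]dodeca-2,6-dien-10-yn-1-ol (CH2OH trans to C8) | OC/C(CO[Si](C(C)C)(C(C)C)C(C)C)=C/[C@@H](OCc1ccc(OC)cc1)C/C(C)=C\[C@@H](O[Si](C)(C)C(C)(C)C)CC#CCOC1CCCCO1 | intermediate
21 | C12 chloride of 20 (CH2Cl trans to C8; C6-OTHP, C2-OTBS, C8-OPMB, C13-OTIPS) | ClC/C(CO[Si](C(C)C)(C(C)C)C(C)C)=C/[C@@H](OCc1ccc(OC)cc1)C/C(C)=C\[C@@H](O[Si](C)(C)C(C)(C)C)CC#CCOC1CCCCO1 | intermediate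
22 | (5S,6Z,9S,10E)-5-(tert-butyldimethylsilyloxy)-12-chloro-9-(4-methoxybenzyloxy)-7-methyl-11-[(triisopropylsilyloxy)methyl]dodeca-6,10-dien-2-yn-1-ol | ClC/C(CO[Si](C(C)C)(C(C)C)C(C)C)=C/[C@@H](OCc1ccc(OC)cc1)C/C(C)=C\[C@@H](O[Si](C)(C)C(C)(C)C)CC#CCO | intermediate
23 | sodium alkoxide of 22 | ClC/C(CO[Si](C(C)C)(C(C)C)C(C)C)=C/[C@@H](OCc1ccc(OC)cc1)C/C(C)=C\[C@@H](O[Si](C)(C)C(C)(C)C)CC#CC[O-].[Na+] | intermediate
24 | (3Z,5S,7Z,9S)-9-(tert-butyldimethylsilyloxy)-5-(4-methoxybenzyloxy)-7-methyl-3-[(triisopropylsilyloxy)methyl]-1-oxacyclotrideca-3,7-dien-11-yne (ring: O, C12, C11=C7, C8, C9, C10=C1, C2, C3, C4≡C5, C6; C12 trans to C8) | O1C/C(CO[Si](C(C)C)(C(C)C)C(C)C)=C/[C@@H](OCc2ccc(OC)cc2)C/C(C)=C\[C@@H](O[Si](C)(C)C(C)(C)C)CC#CC1 | intermediate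
25 | C6-lithiated 24 (propargyl/allenyl lithium) | O1C/C(CO[Si](C(C)C)(C(C)C)C(C)C)=C/[C@@H](OCc2ccc(OC)cc2)C/C(C)=C\[C@@H](O[Si](C)(C)C(C)(C)C)CC#CC1[Li] | intermediate
26 | (1S,5S,6Z,9S,10S)-5-(tert-butyldimethylsilyloxy)-9-(4-methoxybenzyloxy)-7-methyl-10-[3-(triisopropylsilyloxy)prop-1-en-2-yl]cyclodec-6-en-2-yn-1-ol (germacrane locants 2S,6S,7S,8S; H6/H7 trans, O6 and O8 cis) | COc1ccc(CO[C@H]2C/C(C)=C\[C@@H](O[Si](C)(C)C(C)(C)C)CC#C[C@@H](O)[C@@H]2C(=C)CO[Si](C(C)C)(C(C)C)C(C)C)cc1 | intermediate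
27 | sodium cyclic alkoxy(alkenyl)bis(2-methoxyethoxy)aluminate from 26 (Al on C4 and O6) | COc1ccc(CO[C@H]2C/C(C)=C\[C@@H](O[Si](C)(C)C(C)(C)C)C/C3=C/[C@@H](O[Al-]3(OCCOC)OCCOC)[C@@H]2C(=C)CO[Si](C(C)C)(C(C)C)C(C)C)cc1.[Na+] | intermediate
28 | (1S,2Z,5S,6Z,9S,10S)-5-(tert-butyldimethylsilyloxy)-3-iodo-9-(4-methoxybenzyloxy)-7-methyl-10-[3-(triisopropylsilyloxy)prop-1-en-2-yl]cyclodeca-2,6-dien-1-ol | COc1ccc(CO[C@H]2C/C(C)=C\[C@@H](O[Si](C)(C)C(C)(C)C)C/C(I)=C/[C@@H](O)[C@@H]2C(=C)CO[Si](C(C)C)(C(C)C)C(C)C)cc1 | intermediate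
29 | (1R,2E,5S,6Z,9S,10S)-5-(tert-butyldimethylsilyloxy)-9-(4-methoxybenzyloxy)-3,7-dimethyl-10-[3-(triisopropylsilyloxy)prop-1-en-2-yl]cyclodeca-2,6-dien-1-ol | COc1ccc(CO[C@H]2C/C(C)=C\[C@@H](O[Si](C)(C)C(C)(C)C)C/C(C)=C/[C@@H](O)[C@@H]2C(=C)CO[Si](C(C)C)(C(C)C)C(C)C)cc1 | intermediate
30 | 4,5-epoxide of 29, germacrane locants (2S,4R,5R,6S,7S,8S) | COc1ccc(CO[C@H]2C/C(C)=C\[C@@H](O[Si](C)(C)C(C)(C)C)C[C@@]3(C)O[C@@H]3[C@@H](O)[C@@H]2C(=C)CO[Si](C(C)C)(C(C)C)C(C)C)cc1 | intermediate
31 | O6-borinate, C12-borane of 30 (two 9-borabicyclo[3.3.1]nonan-9-yl groups) | COc1ccc(CO[C@H]2C/C(C)=C\[C@@H](O[Si](C)(C)C(C)(C)C)C[C@@]3(C)O[C@@H]3[C@@H](OB3C4CCCC3CCC4)[C@@H]2C(CB2C3CCCC2CCC3)CO[Si](C(C)C)(C(C)C)C(C)C)cc1 | intermediate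
32 | C6,C12-diol, (2S,4R,5R,6S,7S,8S), C11 epimers | COc1ccc(CO[C@H]2C/C(C)=C\[C@@H](O[Si](C)(C)C(C)(C)C)C[C@@]3(C)O[C@@H]3[C@@H](O)[C@@H]2C(CO)CO[Si](C(C)C)(C(C)C)C(C)C)cc1 | intermediate
33 | 6,12-lactol | COc1ccc(CO[C@H]2C/C(C)=C\[C@@H](O[Si](C)(C)C(C)(C)C)C[C@@]3(C)O[C@@H]3[C@H]3OC(O)C(CO[Si](C(C)C)(C(C)C)C(C)C)[C@H]23)cc1 | intermediate
34 | trans-fused 6,12-lactone, (2S,4R,5R,6S,7R,8S), C11 epimers, C13-OTIPS | COc1ccc(CO[C@H]2C/C(C)=C\[C@@H](O[Si](C)(C)C(C)(C)C)C[C@@]3(C)O[C@@H]3[C@H]3OC(=O)C(CO[Si](C(C)C)(C(C)C)C(C)C)[C@H]23)cc1 | intermediate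
35 | lithium enolate of 34 | COc1ccc(CO[C@H]2C/C(C)=C\[C@@H](O[Si](C)(C)C(C)(C)C)C[C@@]3(C)O[C@@H]3[C@H]3OC(O[Li])=C(CO[Si](C(C)C)(C(C)C)C(C)C)[C@H]23)cc1 | intermediate
36 | (11R)-11-phenylselanyl lactone, selenium cis to H7 | COc1ccc(CO[C@H]2C/C(C)=C\[C@@H](O[Si](C)(C)C(C)(C)C)C[C@@]3(C)O[C@@H]3[C@H]3OC(=O)[C@@](CO[Si](C(C)C)(C(C)C)C(C)C)([Se]c4ccccc4)[C@H]23)cc1 | intermediate
37 | selenoxide of 36 | COc1ccc(CO[C@H]2C/C(C)=C\[C@@H](O[Si](C)(C)C(C)(C)C)C[C@@]3(C)O[C@@H]3[C@H]3OC(=O)[C@@](CO[Si](C(C)C)(C(C)C)C(C)C)([Se](=O)c4ccccc4)[C@H]23)cc1 | intermediate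
38 | 7(11)-butenolide, (2S,4R,5R,6S,8S), O2-TBS, O8-PMB, O13-TIPS | COc1ccc(CO[C@H]2C/C(C)=C\[C@@H](O[Si](C)(C)C(C)(C)C)C[C@@]3(C)O[C@@H]3[C@H]3OC(=O)C(CO[Si](C(C)C)(C(C)C)C(C)C)=C23)cc1 | intermediate
39 | C8 alcohol of 38 | O[C@H]1C/C(C)=C\[C@@H](O[Si](C)(C)C(C)(C)C)C[C@@]2(C)O[C@@H]2[C@H]2OC(=O)C(CO[Si](C(C)C)(C(C)C)C(C)C)=C12 | intermediate
40 | C8 methacrylate, O2-TBS, O13-TIPS | C=C(C)C(=O)O[C@H]1C/C(C)=C\[C@@H](O[Si](C)(C)C(C)(C)C)C[C@@]2(C)O[C@@H]2[C@H]2OC(=O)C(CO[Si](C(C)C)(C(C)C)C(C)C)=C12 | intermediate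
41 | C8 methacrylate C2,C13-diol | C=C(C)C(=O)O[C@H]1C/C(C)=C\[C@@H](O)C[C@@]2(C)O[C@@H]2[C@H]2OC(=O)C(CO)=C12 | intermediate
42 | CNP0268364.3, (2S,4R,5R,6S,8S,1(10)Z) | C=C(C)C(=O)O[C@H]1C/C(C)=C\[C@@H](OC(C)=O)C[C@@]2(C)O[C@@H]2[C@H]2OC(=O)C(COC(C)=O)=C12 | target

**Step count**

Total: 28 steps. Longest linear sequence: 27 steps (steps 1–10 and 12–28; step 11 is a one-step side branch).

**Steps most likely to fail**

1. Step 17. The medium ring may force the envelope into the syn pathway or bring C6 onto the alkene face syn to the C8–OPMB bond, so that the carbinol forms with the wrong configuration at C6. Fallback (sets out from 24, returns at 26): the rearrangement is run as before and the (6R)-configured alcohol, 6-epi-26 F1, is kept. A Mitsunobu reaction (4-nitrobenzoic acid, PPh3, DIAD, toluene, 0 °C) displaces the activated propargylic hydroxyl with inversion to give the (6S)-4-nitrobenzoate F2, and methanolysis (K2CO3, MeOH) should return 26.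

2. Step 23 (with step 24). The lithium enolate may lose triisopropylsilanolate from C13 by β-elimination before it is trapped, or selenium may enter trans to H7 so that the selenoxide cannot reach H7. Fallback (sets out from 34, returns at 38): LiN(iPr)2 is added to a premixed solution of 34 and Me3SiCl at −78 °C, so the enolate is silylated as it forms and gives the trimethylsilyl ketene acetal F3. Saegusa–Ito dehydrosilylation with Pd(OAc)2 in MeCN should then form the C7=C11 bond through a palladium enolate whose β-hydride elimination is not tied to one face of C11.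

3. Step 12. The phosphonate carbanion may expel silanolate (forming the vinylphosphonate) faster than it adds to the aldehyde, or the base may erode the configuration at C8. Fallback (sets out from 15, returns at 19): Wittig olefination with the neutral stabilised ylide ethyl 3-(triisopropylsilyloxy)-2-(triphenylphosphoranylidene)propanoate F4, made from commercial Ph3P=CHCO2Et (2 equiv) and TOM-Cl by C-alkylation and transylidation. Heating with 15 in toluene at 60 °C involves no anion with a β-leaving group and no added base, and should give 19 with the ester trans to C8.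

**Further compounds**

F1 | step 17 | (1R,5S,6Z,9S,10S)-5-(tert-butyldimethylsilyloxy)-9-(4-methoxybenzyloxy)-7-methyl-10-[3-(triisopropylsilyloxy)prop-1-en-2-yl]cyclodec-6-en-2-yn-1-ol (C6 epimer of 26) | COc1ccc(CO[C@H]2C/C(C)=C\[C@@H](O[Si](C)(C)C(C)(C)C)CC#C[C@H](O)[C@@H]2C(=C)CO[Si](C(C)C)(C(C)C)C(C)C)cc1
F2 | step 17 | 4-nitrobenzoate of 26 (6S) | COc1ccc(CO[C@H]2C/C(C)=C\[C@@H](O[Si](C)(C)C(C)(C)C)CC#C[C@@H](OC(=O)c3ccc(cc3)[N+](=O)[O-])[C@@H]2C(=C)CO[Si](C(C)C)(C(C)C)C(C)C)cc1
F3 | step 23 | trimethylsilyl ketene acetal of 34 | COc1ccc(CO[C@H]2C/C(C)=C\[C@@H](O[Si](C)(C)C(C)(C)C)C[C@@]3(C)O[C@@H]3[C@H]3OC(O[Si](C)(C)C)=C(CO[Si](C(C)C)(C(C)C)C(C)C)[C@H]23)cc1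
F4 | step 12 | ethyl 3-(triisopropylsilyloxy)-2-(triphenylphosphoranylidene)propanoate | CCOC(=O)C(CO[Si](C(C)C)(C(C)C)C(C)C)=P(c1ccccc1)(c1ccccc1)c1ccccc1
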